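**Retrosynthetic overview**

1. Rings are lettered A (2,4,6-trihydroxyphenoxy end) to H (3,4,5-trihydroxyphenoxy end); position 1 of each ring is the carbon whose ether oxygen points toward ring A. The strategy rests on ring D: D1 carries the oxygen to C6 (ring C, position 6), D3 and D5 carry hydroxyls, and D4 carries the oxygen to E1. D4 and E1 each have two ortho oxygens, so D4–O–E1 is a tetra-ortho-substituted diaryl ether that aryl coupling handles badly. The D3-hydroxyl/D1-ether 1,3-relation flanking that link is the resorcinol monoether pattern of a vinylketene–ynol ether benzannulation.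
2. Key disconnection: ring D is cut into a 4-aryloxy-3-ethoxycyclobutenone (ring E already on the oxygen of its sp3 carbon, made from an aryloxyketene and ethoxyacetylene) and an aryl ethynyl ether that carries rings A–B–C. Three C–C bonds form, and no aryl–oxygen bond is made at D4 or D1.
3. Every other ether is a CuI-catalysed Ullmann coupling in which the doubly flanked or more hindered carbon keeps its oxygen as the phenol: A1–OH + B1–Br, B4–OH + C1–I, G6–OH + H1–Br, G1–OH + F5–I and, last, E2–OH + F1–Br. The A–B arm is therefore put on ring C before the ethynyl ether is made, because B4 is doubly flanked like D4.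
4. Ring order: rings A, B, C, E, F, G and H are bought as benzenes (E and G come from one phenol made by directed metalation). Ring D is the only ring built; afterwards its new phenol is ethylated, the ring-E acetal removed, the F–G–H arm attached and all 21 alkyl ethers cleaved.

Key step: step 16

Remark: the target has no stereocenter; the cyclobutenone and the two later sp3-containing intermediates of the key step are racemic and their centers vanish on aromatisation.
Name shorthand: ArE = 6-(methoxymethoxy)-2,3,4-trimethoxyphenyl; ArC = 6-[2,6-dimethoxy-4-(2,4,6-trimethoxyphenoxy)phenoxy]-2,3,4-trimethoxyphenyl.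

**Route**

Step 1
Reactants: 1 3,4,5-trimethoxyphenol
Product: 2 5-(methoxymethoxy)-1,2,3-trimethoxybenzene
Conditions: NaH, THF/DMF, 0 °C; MOMCl, 0 °C → rt
Reagents that add atoms: chloromethyl methyl ether (MOMCl), COCCl
Why: Williamson-type O-alkylation of the phenoxide should give the acetal, which both protects the oxygen and directs the metalation of step 2.

Step 2
Reactants: 2 5-(methoxymethoxy)-1,2,3-trimethoxybenzene
Product: 5 6-(methoxymethoxy)-2,3,4-trimethoxyphenol, via aryllithium 3 (not isolated), via dimethyl arylboronate 4 (not isolated)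
Conditions: n-BuLi, THF, 0 °C → rt; B(OMe)3, −78 °C → rt; AcOH, 30% H2O2, 0 °C → rt
Reagents that add atoms: hydrogen peroxide, OO
Why: Directed ortho-metalation should place lithium on one of the two equivalent carbons lying between the acetal and a methoxy group, and borylation followed by oxidative C–B to C–O conversion should give the doubly flanked phenol.

Step 3
Reactants: 5 6-(methoxymethoxy)-2,3,4-trimethoxyphenol; 6 ethyl bromoacetate
Product: 7 ethyl 2-[6-(methoxymethoxy)-2,3,4-trimethoxyphenoxy]acetate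
Conditions: K2CO3, DMF, 50 °C
Reagents that add atoms: none
Why: Williamson ether synthesis, the phenoxide displacing bromide from the unhindered α-bromo ester by SN2.

Step 4
Reactants: 7 ethyl 2-[6-(methoxymethoxy)-2,3,4-trimethoxyphenoxy]acetate
Product: 8 2-[6-(methoxymethoxy)-2,3,4-trimethoxyphenoxy]acetic acid
Conditions: LiOH·H2O, THF/H2O, rt; cold 1 M HCl to pH 3, immediate extraction
Reagents that add atoms: lithium hydroxide, [Li+].[OH-]
Why: Ester saponification under mild base, with only a brief cold acidification so that the acid-labile acetal should survive.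

Step 5
Reactants: 8 2-[6-(methoxymethoxy)-2,3,4-trimethoxyphenoxy]acetic acid; 9 ethoxyacetylene
Product: 12 3-ethoxy-4-[6-(methoxymethoxy)-2,3,4-trimethoxyphenoxy]cyclobut-2-en-1-one (racemic), via acid chloride 10 (not isolated), via aryloxyketene 11 (not isolated)
Conditions: 1-chloro-N,N,2-trimethylprop-1-en-1-amine, CH2Cl2, 0 °C → rt; then slow addition to 9 (3 equiv), Et3N, Et2O, 0 °C → rt
Reagents that add atoms: none
Why: The neutral chloroenamine should give the acid chloride without releasing HCl (acetal intact), dehydrochlorination should give the aryloxyketene, and ketene–ynol ether [2+2] cycloaddition, with the nucleophilic CH carbon of ethoxyacetylene bonding to the ketene carbonyl carbon, should give the 3-ethoxycyclobutenone as a racemate.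

Step 6
Reactants: 13 4-bromo-2,6-dimethoxyphenol
Product: 14 2-(benzyloxy)-5-bromo-1,3-dimethoxybenzene
Conditions: BnBr, K2CO3, DMF, rt
Reagents that add atoms: benzyl bromide, BrCc1ccccc1
Why: Williamson benzylation masks the phenol so that it cannot compete as a nucleophile in step 7.

Step 7
Reactants: 14 2-(benzyloxy)-5-bromo-1,3-dimethoxybenzene; 15 2,4,6-trimethoxyphenol
Product: 16 2-(benzyloxy)-1,3-dimethoxy-5-(2,4,6-trimethoxyphenoxy)benzene
Conditions: CuI (10 mol %), picolinic acid (20 mol %), K3PO4, DMSO, 90 °C, argon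
Reagents that add atoms: none
Why: Ullmann diaryl ether synthesis should tolerate the 2,6-disubstituted phenol because the hindrance sits on the nucleophile while the bromide has two free ortho positions.

Step 8
Reactants: 16 2-(benzyloxy)-1,3-dimethoxy-5-(2,4,6-trimethoxyphenoxy)benzene
Product: 17 2,6-dimethoxy-4-(2,4,6-trimethoxyphenoxy)phenol
Conditions: H2 (1 atm), Pd/C, EtOAc/MeOH, rt
Reagents that add atoms: none
Why: Catalytic hydrogenolysis should cleave only the benzylic C–O bond and leave diaryl and methyl ethers untouched.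

Step 9
Reactants: 18 2,3,4-trimethoxybenzaldehyde
Product: 20 2,3,4-trimethoxyphenol, via aryl formate 19 (not isolated)
Conditions: mCPBA, CH2Cl2, rt; K2CO3 (cat.), MeOH, rt
Reagents that add atoms: 3-chloroperoxybenzoic acid (mCPBA), OOC(=O)c1cccc(Cl)c1
Why: Baeyer–Villiger (Dakin-type) oxidation, in which the electron-rich aryl group migrates to oxygen and the resulting formate is removed by methanolysis.

Step 10
Reactants: 20 2,3,4-trimethoxyphenol
Product: 21 1-(methoxymethoxy)-2,3,4-trimethoxybenzene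
Conditions: NaH, THF/DMF, 0 °C; MOMCl, 0 °C → rt
Reagents that add atoms: chloromethyl methyl ether (MOMCl), COCCl
Why: Williamson-type acetal protection as in step 1, installing the directing group for step 11.

Step 11
Reactants: 21 1-(methoxymethoxy)-2,3,4-trimethoxybenzene
Product: 23 1-iodo-2-(methoxymethoxy)-3,4,5-trimethoxybenzene, via aryllithium 22 (not isolated)
Conditions: n-BuLi, THF, 0 °C; I2, THF, −78 °C → rt
Reagents that add atoms: iodine, II
Why: Directed ortho-metalation, the chelating acetal outranking methoxy as directing group so that lithiation and iodine quench should occur at the carbon next to it.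

Step 12
Reactants: 23 1-iodo-2-(methoxymethoxy)-3,4,5-trimethoxybenzene; 17 2,6-dimethoxy-4-(2,4,6-trimethoxyphenoxy)phenol
Product: 24 1-[2,6-dimethoxy-4-(2,4,6-trimethoxyphenoxy)phenoxy]-2-(methoxymethoxy)-3,4,5-trimethoxybenzene
Conditions: CuI (10 mol %), picolinic acid (20 mol %), K3PO4, DMSO, 90–100 °C, argon
Reagents that add atoms: none
Why: Ullmann diaryl ether synthesis in the favourable polarity, the doubly flanked B4 oxygen acting as the phenol nucleophile and the ring-C iodide carrying only one ortho substituent.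

Step 13
Reactants: 24 1-[2,6-dimethoxy-4-(2,4,6-trimethoxyphenoxy)phenoxy]-2-(methoxymethoxy)-3,4,5-trimethoxybenzene
Product: 25 6-[2,6-dimethoxy-4-(2,4,6-trimethoxyphenoxy)phenoxy]-2,3,4-trimethoxyphenol
Conditions: HCl (cat.), MeOH/THF, 50 °C
Reagents that add atoms: none
Why: Acid-catalysed acetal methanolysis should free the phenol while methanol traps the formaldehyde unit and aryl ethers stay intact.

Step 14
Reactants: 25 6-[2,6-dimethoxy-4-(2,4,6-trimethoxyphenoxy)phenoxy]-2,3,4-trimethoxyphenol; 26 trichloroethylene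
Product: 27 2-{[(E)-1,2-dichloroethenyl]oxy}-1-[2,6-dimethoxy-4-(2,4,6-trimethoxyphenoxy)phenoxy]-3,4,5-trimethoxybenzene
Conditions: KH, THF, 0 °C; 26, −50 °C → rt
Reagents that add atoms: none
Why: The potassium phenoxide should add in anti fashion to dichloroacetylene formed in situ from trichloroethylene (base-mediated elimination–addition), giving the (E)-dichlorovinyl ether even from a hindered phenol.

Step 15
Reactants: 27 2-{[(E)-1,2-dichloroethenyl]oxy}-1-[2,6-dimethoxy-4-(2,4,6-trimethoxyphenoxy)phenoxy]-3,4,5-trimethoxybenzene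
Product: 30 1-[2,6-dimethoxy-4-(2,4,6-trimethoxyphenoxy)phenoxy]-2-(ethynyloxy)-3,4,5-trimethoxybenzene, via chloroethynyl ether 28 (not isolated), via lithium acetylide 29 (not isolated)
Conditions: n-BuLi (2.5 equiv), THF, −78 → −40 °C; MeOH, −78 °C; cold work-up, used at once
Reagents that add atoms: none
Why: Dehydrochlorination to the chloroalkynyl ether, chlorine–lithium exchange and protonation (the standard dichlorovinyl ether route to terminal ynol ethers) should occur at −78 °C, where ring lithiation does not compete.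

Step 16
Reactants: 12 3-ethoxy-4-[6-(methoxymethoxy)-2,3,4-trimethoxyphenoxy]cyclobut-2-en-1-one (1.5 equiv); 30 1-[2,6-dimethoxy-4-(2,4,6-trimethoxyphenoxy)phenoxy]-2-(ethynyloxy)-3,4,5-trimethoxybenzene
Product: 35 5-(ArC-oxy)-3-ethoxy-2-(ArE-oxy)phenol, via vinylketene 31 (not isolated), via vinylcyclobutenone 32 (not isolated), via dienylketene 33 (not isolated), via cyclohexadienone 34 (not isolated)
Conditions: toluene (0.1 M), 80 °C then 110 °C, argon; then K2CO3, MeOH, rt (cleaves any O-acylated 35)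
Reagents that add atoms: none
Why: Heating should open 12 by four-electron electrocyclic cleavage (aryloxy group turning outward) to vinylketene 31, whose ketene C=C bond adds ethynyl ether 30 in a [2+2] cycloaddition to give vinylcyclobutenone 32; a second four-electron opening gives dienylketene 33, and six-electron electrocyclisation to dienone 34 followed by enolisation delivers phenol 35. This is the Danheiser benzannulation of a cyclobutenone with an ynol ether, the known route to resorcinol monoethers, run here with an aryl ynol ether. Ring D is the only ring closed, and it closes by thermal disrotatory six-electron electrocyclisation of 33, which joins the ketene carbon to the aryloxy-bearing diene terminus after the [2+2] step has made the other two C–C bonds. No stereocenter is set, since the sp3 centers of 12, 32 and 34 are racemic and are erased on aromatisation. The selectivity needed is the orientation of the ketene–alkyne addition, and the polarisation of the ynol ether secures it: its unsubstituted nucleophilic carbon bonds to the electrophilic ketene carbonyl carbon, so the ring-C oxygen ends meta to the new hydroxyl and para to the ring-E oxygen. The ring openings are reversible, so both diene geometries should funnel to 35, and the ethoxy group of 12 fixes the second oxygen ortho to the ring-E ether.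

Step 17
Reactants: 35 5-(ArC-oxy)-3-ethoxy-2-(ArE-oxy)phenol
Product: 36 5-(ArC-oxy)-1,3-diethoxy-2-(ArE-oxy)benzene
Conditions: EtI, K2CO3, DMF, 50 °C
Reagents that add atoms: iodoethane, CCI
Why: Williamson ethylation caps the ring-D phenol so that it cannot compete in step 24 and makes ring D symmetrical.

Step 18
Reactants: 36 5-(ArC-oxy)-1,3-diethoxy-2-(ArE-oxy)benzene
Product: 37 2-[4-(ArC-oxy)-2,6-diethoxyphenoxy]-3,4,5-trimethoxyphenol
Conditions: HCl (cat.), MeOH/THF, 50 °C
Reagents that add atoms: none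
Why: Acid-catalysed acetal methanolysis should free the E2 hydroxyl without touching methyl, ethyl or diaryl ethers.

Step 19
Reactants: 5 6-(methoxymethoxy)-2,3,4-trimethoxyphenol; 38 5-bromo-1,2,3-trimethoxybenzene
Product: 39 1-(methoxymethoxy)-3,4,5-trimethoxy-2-(3,4,5-trimethoxyphenoxy)benzene
Conditions: CuI (10 mol %), picolinic acid (20 mol %), K3PO4, DMSO, 90 °C, argon
Reagents that add atoms: none
Why: Ullmann diaryl ether synthesis between the hindered G6 phenol and a bromide with two free ortho positions, the same favourable pairing as in step 7.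

Step 20
Reactants: 39 1-(methoxymethoxy)-3,4,5-trimethoxy-2-(3,4,5-trimethoxyphenoxy)benzene
Product: 40 3,4,5-trimethoxy-2-(3,4,5-trimethoxyphenoxy)phenol
Conditions: HCl (cat.), MeOH, 50 °C
Reagents that add atoms: none
Why: Acid-catalysed acetal methanolysis should free the G1 hydroxyl.

Step 21
Reactants: 41 4-bromo-2-methoxyphenol
Product: 42 4-bromo-2-iodo-6-methoxyphenol
Conditions: NIS, TsOH (cat.), MeCN, rt
Reagents that add atoms: N-iodosuccinimide, O=C1CCC(=O)N1I
Why: Electrophilic aromatic iodination should go ortho to the free hydroxyl, the strongest activator, since the para position is blocked by bromine.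

Step 22
Reactants: 42 4-bromo-2-iodo-6-methoxyphenol
Product: 43 5-bromo-1-iodo-2,3-dimethoxybenzene
Conditions: MeI, K2CO3, acetone, reflux
Reagents that add atoms: iodomethane, CI
Why: Williamson methylation of the phenol.

Step 23
Reactants: 40 3,4,5-trimethoxy-2-(3,4,5-trimethoxyphenoxy)phenol; 43 5-bromo-1-iodo-2,3-dimethoxybenzene (slight excess)
Product: 44 5-bromo-1,2-dimethoxy-3-[3,4,5-trimethoxy-2-(3,4,5-trimethoxyphenoxy)phenoxy]benzene
Conditions: CuI (10 mol %), picolinic acid (20 mol %), K3PO4, DMSO, 75 °C, argon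
Reagents that add atoms: none
Why: Ullmann diaryl ether synthesis made chemoselective by the weaker C–I bond, which should react at a temperature at which the aryl bromide needed for step 24 is still inert.

Step 24
Reactants: 37 2-[4-(ArC-oxy)-2,6-diethoxyphenoxy]-3,4,5-trimethoxyphenol; 44 5-bromo-1,2-dimethoxy-3-[3,4,5-trimethoxy-2-(3,4,5-trimethoxyphenoxy)phenoxy]benzene
Product: 45 2-[4-(ArC-oxy)-2,6-diethoxyphenoxy]-1-{3,4-dimethoxy-5-[3,4,5-trimethoxy-2-(3,4,5-trimethoxyphenoxy)phenoxy]phenoxy}-3,4,5-trimethoxybenzene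
Conditions: CuI (20 mol %), picolinic acid (40 mol %), K3PO4, DMSO, 100 °C, argon
Reagents that add atoms: none
Why: Ullmann diaryl ether synthesis joining the two fragments, the F1 bromide having two free ortho positions and the E2 phenol only one ortho substituent.

Step 25
Reactants: 45 2-[4-(ArC-oxy)-2,6-diethoxyphenoxy]-1-{3,4-dimethoxy-5-[3,4,5-trimethoxy-2-(3,4,5-trimethoxyphenoxy)phenoxy]phenoxy}-3,4,5-trimethoxybenzene
Product: 46 CNP0309601.0 (octamer A–H with all 21 hydroxyls free)
Conditions: BBr3 (large excess), CH2Cl2, −78 °C → rt, argon; MeOH then H2O, 0 °C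
Reagents that add atoms: none
Why: Lewis-acid ether cleavage, in which BBr3 complexes each alkoxy oxygen and bromide attacks the methyl or ethyl carbon by SN2, while the seven diaryl ether links offer no sp3 carbon and should remain.

**Compound list**

1 | 3,4,5-trimethoxyphenol | COc1cc(O)cc(OC)c1OC | starting material
2 | 5-(methoxymethoxy)-1,2,3-trimethoxybenzene | COCOc1cc(OC)c(OC)c(OC)c1 | intermediate
3 | [6-(methoxymethoxy)-2,3,4-trimethoxyphenyl]lithium | [Li]c1c(OCOC)cc(OC)c(OC)c1OC | intermediate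
4 | dimethyl [6-(methoxymethoxy)-2,3,4-trimethoxyphenyl]boronate | COB(OC)c1c(OCOC)cc(OC)c(OC)c1OC | intermediate
5 | 6-(methoxymethoxy)-2,3,4-trimethoxyphenol | COCOc1cc(OC)c(OC)c(OC)c1O | intermediate
6 | ethyl bromoacetate | CCOC(=O)CBr | starting material
7 | ethyl 2-[6-(methoxymethoxy)-2,3,4-trimethoxyphenoxy]acetate | CCOC(=O)COc1c(OCOC)cc(OC)c(OC)c1OC | intermediate
8 | 2-[6-(methoxymethoxy)-2,3,4-trimethoxyphenoxy]acetic acid | OC(=O)COc1c(OCOC)cc(OC)c(OC)c1OC | intermediate
9 | ethoxyacetylene | CCOC#C | starting material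
10 | 2-[6-(methoxymethoxy)-2,3,4-trimethoxyphenoxy]acetyl chloride | ClC(=O)COc1c(OCOC)cc(OC)c(OC)c1OC | intermediate
11 | 2-[6-(methoxymethoxy)-2,3,4-trimethoxyphenoxy]ethen-1-one (aryloxyketene) | O=C=COc1c(OCOC)cc(OC)c(OC)c1OC | intermediate
12 | 3-ethoxy-4-[6-(methoxymethoxy)-2,3,4-trimethoxyphenoxy]cyclobut-2-en-1-one (racemic) | CCOC1=CC(=O)C1Oc2c(OCOC)cc(OC)c(OC)c2OC | intermediate
13 | 4-bromo-2,6-dimethoxyphenol | COc1cc(Br)cc(OC)c1O | starting material
14 | 2-(benzyloxy)-5-bromo-1,3-dimethoxybenzene | COc1cc(Br)cc(OC)c1OCc1ccccc1 | intermediate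
15 | 2,4,6-trimethoxyphenol | COc1cc(OC)c(O)c(OC)c1 | starting material
16 | 2-(benzyloxy)-1,3-dimethoxy-5-(2,4,6-trimethoxyphenoxy)benzene | COc1cc(OC)c(Oc2cc(OC)c(OCc3ccccc3)c(OC)c2)c(OC)c1 | intermediate
17 | 2,6-dimethoxy-4-(2,4,6-trimethoxyphenoxy)phenol | COc1cc(OC)c(Oc2cc(OC)c(O)c(OC)c2)c(OC)c1 | intermediate
18 | 2,3,4-trimethoxybenzaldehyde | COc1ccc(C=O)c(OC)c1OC | starting material
19 | 2,3,4-trimethoxyphenyl formate | O=COc1ccc(OC)c(OC)c1OC | intermediate
20 | 2,3,4-trimethoxyphenol | COc1ccc(O)c(OC)c1OC | intermediate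
21 | 1-(methoxymethoxy)-2,3,4-trimethoxybenzene | COCOc1ccc(OC)c(OC)c1OC | intermediate
22 | [2-(methoxymethoxy)-3,4,5-trimethoxyphenyl]lithium | [Li]c1cc(OC)c(OC)c(OC)c1OCOC | intermediate
23 | 1-iodo-2-(methoxymethoxy)-3,4,5-trimethoxybenzene | COCOc1c(I)cc(OC)c(OC)c1OC | intermediate
24 | 1-[2,6-dimethoxy-4-(2,4,6-trimethoxyphenoxy)phenoxy]-2-(methoxymethoxy)-3,4,5-trimethoxybenzene | COCOc1c(Oc2c(OC)cc(Oc3c(OC)cc(OC)cc3OC)cc2OC)cc(OC)c(OC)c1OC | intermediate
25 | 6-[2,6-dimethoxy-4-(2,4,6-trimethoxyphenoxy)phenoxy]-2,3,4-trimethoxyphenol | Oc1c(Oc2c(OC)cc(Oc3c(OC)cc(OC)cc3OC)cc2OC)cc(OC)c(OC)c1OC | intermediate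
26 | trichloroethylene | ClC=C(Cl)Cl | starting material
27 | 2-{[(E)-1,2-dichloroethenyl]oxy}-1-[2,6-dimethoxy-4-(2,4,6-trimethoxyphenoxy)phenoxy]-3,4,5-trimethoxybenzene | Cl/C=C(/Cl)Oc1c(Oc2c(OC)cc(Oc3c(OC)cc(OC)cc3OC)cc2OC)cc(OC)c(OC)c1OC | intermediate
28 | 2-[(chloroethynyl)oxy]-1-[2,6-dimethoxy-4-(2,4,6-trimethoxyphenoxy)phenoxy]-3,4,5-trimethoxybenzene | ClC#COc1c(Oc2c(OC)cc(Oc3c(OC)cc(OC)cc3OC)cc2OC)cc(OC)c(OC)c1OC | intermediate
29 | lithium acetylide of 30 (ArC–O–C≡C–Li) | [Li]C#COc1c(Oc2c(OC)cc(Oc3c(OC)cc(OC)cc3OC)cc2OC)cc(OC)c(OC)c1OC | intermediate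
30 | 1-[2,6-dimethoxy-4-(2,4,6-trimethoxyphenoxy)phenoxy]-2-(ethynyloxy)-3,4,5-trimethoxybenzene | C#COc1c(Oc2c(OC)cc(Oc3c(OC)cc(OC)cc3OC)cc2OC)cc(OC)c(OC)c1OC | intermediate
31 | (3Z)-3-ethoxy-4-(ArE-oxy)buta-1,3-dien-1-one (vinylketene) | O=C=C/C(OCC)=C/Oc1c(OCOC)cc(OC)c(OC)c1OC | intermediate
32 | 3-(ArC-oxy)-4-[(Z)-1-ethoxy-2-(ArE-oxy)ethenyl]cyclobut-2-en-1-one (racemic) | O=C1C=C(Oc2c(Oc3c(OC)cc(Oc4c(OC)cc(OC)cc4OC)cc3OC)cc(OC)c(OC)c2OC)C1/C(OCC)=C/Oc5c(OCOC)cc(OC)c(OC)c5OC | intermediate
33 | (3E,5Z)-3-(ArC-oxy)-5-ethoxy-6-(ArE-oxy)hexa-1,3,5-trien-1-one (dienylketene) | O=C=C/C(Oc1c(Oc2c(OC)cc(Oc3c(OC)cc(OC)cc3OC)cc2OC)cc(OC)c(OC)c1OC)=C\C(OCC)=C\Oc4c(OCOC)cc(OC)c(OC)c4OC | intermediate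
34 | 3-(ArC-oxy)-5-ethoxy-6-(ArE-oxy)cyclohexa-2,4-dien-1-one (racemic) | O=C1C=C(Oc2c(Oc3c(OC)cc(Oc4c(OC)cc(OC)cc4OC)cc3OC)cc(OC)c(OC)c2OC)C=C(OCC)C1Oc5c(OCOC)cc(OC)c(OC)c5OC | intermediate
35 | 5-(ArC-oxy)-3-ethoxy-2-(ArE-oxy)phenol (A–B–C–D–E pentamer, free ring-D phenol) | Oc1cc(Oc2c(Oc3c(OC)cc(Oc4c(OC)cc(OC)cc4OC)cc3OC)cc(OC)c(OC)c2OC)cc(OCC)c1Oc5c(OCOC)cc(OC)c(OC)c5OC | intermediate
36 | 5-(ArC-oxy)-1,3-diethoxy-2-(ArE-oxy)benzene | CCOc1cc(Oc2c(Oc3c(OC)cc(Oc4c(OC)cc(OC)cc4OC)cc3OC)cc(OC)c(OC)c2OC)cc(OCC)c1Oc5c(OCOC)cc(OC)c(OC)c5OC | intermediate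
37 | 2-[4-(ArC-oxy)-2,6-diethoxyphenoxy]-3,4,5-trimethoxyphenol | CCOc1cc(Oc2c(Oc3c(OC)cc(Oc4c(OC)cc(OC)cc4OC)cc3OC)cc(OC)c(OC)c2OC)cc(OCC)c1Oc5c(O)cc(OC)c(OC)c5OC | intermediate
38 | 5-bromo-1,2,3-trimethoxybenzene | COc1cc(Br)cc(OC)c1OC | starting material
39 | 1-(methoxymethoxy)-3,4,5-trimethoxy-2-(3,4,5-trimethoxyphenoxy)benzene | COCOc1cc(OC)c(OC)c(OC)c1Oc2cc(OC)c(OC)c(OC)c2 | intermediate
40 | 3,4,5-trimethoxy-2-(3,4,5-trimethoxyphenoxy)phenol | Oc1cc(OC)c(OC)c(OC)c1Oc2cc(OC)c(OC)c(OC)c2 | intermediate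
41 | 4-bromo-2-methoxyphenol | COc1cc(Br)ccc1O | starting material
42 | 4-bromo-2-iodo-6-methoxyphenol | COc1cc(Br)cc(I)c1O | intermediate
43 | 5-bromo-1-iodo-2,3-dimethoxybenzene | COc1cc(Br)cc(I)c1OC | intermediate
44 | 5-bromo-1,2-dimethoxy-3-[3,4,5-trimethoxy-2-(3,4,5-trimethoxyphenoxy)phenoxy]benzene | COc1cc(Br)cc(Oc2cc(OC)c(OC)c(OC)c2Oc3cc(OC)c(OC)c(OC)c3)c1OC | intermediate
45 | 2-[4-(ArC-oxy)-2,6-diethoxyphenoxy]-1-{3,4-dimethoxy-5-[3,4,5-trimethoxy-2-(3,4,5-trimethoxyphenoxy)phenoxy]phenoxy}-3,4,5-trimethoxybenzene (octamer, 19 methyl and 2 ethyl ethers) | CCOc1cc(Oc2c(Oc3c(OC)cc(Oc4c(OC)cc(OC)cc4OC)cc3OC)cc(OC)c(OC)c2OC)cc(OCC)c1Oc5c(Oc6cc(OC)c(OC)c(Oc7cc(OC)c(OC)c(OC)c7Oc8cc(OC)c(OC)c(OC)c8)c6)cc(OC)c(OC)c5OC | intermediate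
46 | CNP0309601.0 (octamer A–H, 21 free hydroxyls) | Oc1cc(O)c(Oc2cc(O)c(Oc3cc(O)c(O)c(O)c3Oc3cc(O)c(Oc4c(Oc5cc(O)c(O)c(Oc6cc(O)c(O)c(O)c6Oc6cc(O)c(O)c(O)c6)c5)cc(O)c(O)c4O)c(O)c3)c(O)c2)c(O)c1 | target

**Totals**

Total step count: 25. Longest linear sequence: 12 steps (18 → 46 through steps 9–18, 24, 25; the branch from 13 through steps 6–8 and 12–18, 24, 25 is equally long).

**Steps most likely to fail**

1. Step 16. The terminal aryl ethynyl ether may oligomerise, and the vinylketene may dimerise, faster than the [2+2] addition at the temperature needed to open the cyclobutenone; the cascade may also stall before the six-electron closure. The fallback builds the D4–O–E1 ether by nucleophilic aromatic substitution instead; it sets out from phenol 5, uses phenol 25, and returns to the route at 36. Commercial 5-bromo-2-fluoro-1,3-dimethylbenzene is brominated at both methyl groups (NBS, AIBN, PhCF3, reflux) to 5-bromo-1,3-bis(dibromomethyl)-2-fluorobenzene F1, and hydrolysis (AgNO3, aqueous EtOH) gives 5-bromo-2-fluorobenzene-1,3-dicarbaldehyde F2. The phenoxide of 5 displaces the fluoride, which two ortho formyl groups activate (K2CO3, DMF, 60 °C), to give 5-bromo-2-(ArE-oxy)benzene-1,3-dicarbaldehyde F3. Double Baeyer–Villiger oxidation and formate methanolysis (mCPBA, NaHCO3, CH2Cl2; K2CO3, MeOH) should give 5-bromo-2-(ArE-oxy)benzene-1,3-diol F4, and EtI/K2CO3 gives 5-bromo-1,3-diethoxy-2-(ArE-oxy)benzene F5. Its unhindered bromide is coupled with hindered phenol 25 (CuI, picolinic acid, K3PO4, DMSO, 100 °C) to give 36.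

2. Step 5. Dimerisation of the aryloxyketene, or loss of the acetal, may outrun the cycloaddition with ethoxyacetylene, and the vinylogous ester may hydrolyse on isolation. The fallback generates the same vinylketene without any cyclobutenone; it sets out from phenol 5 and returns at vinylketene 31, hence at 35. Alkylation of 5 with commercial ethyl (E)-4-bromo-3-ethoxybut-2-enoate (K2CO3, acetone) gives ethyl (E)-3-ethoxy-4-(ArE-oxy)but-2-enoate F6; LiOH (THF/H2O) gives (E)-3-ethoxy-4-(ArE-oxy)but-2-enoic acid F7; and 1-chloro-N,N,2-trimethylprop-1-en-1-amine gives (E)-3-ethoxy-4-(ArE-oxy)but-2-enoyl chloride F8. Et3N in toluene at rt, with 30 present, effects 1,4-dehydrochlorination to 31, which should add 30 at rt and on warming pass through 32, 33 and 34 to 35, so that free 30 is never heated.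

3. Step 25. Cleavage may stop short among the 21 ethers, and the free polyphenol may be lost to air oxidation during isolation. The fallback sets out from 45 and returns at 46. The ethers are cleaved with AlBr3/EtSH (CH2Cl2, 0 °C → rt), and the crude product is acetylated at once (Ac2O, pyridine, DMAP) to the henicosaacetate of the target F9, which can be chromatographed and freed from partly dealkylated material. Acid methanolysis (HCl, degassed MeOH, rt, argon) then releases 46.

**Further compounds**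

F1 | step 16 | 5-bromo-1,3-bis(dibromomethyl)-2-fluorobenzene | Fc1c(C(Br)Br)cc(Br)cc1C(Br)Br
F2 | step 16 | 5-bromo-2-fluorobenzene-1,3-dicarbaldehyde | O=Cc1cc(Br)cc(C=O)c1F
F3 | step 16 | 5-bromo-2-[6-(methoxymethoxy)-2,3,4-trimethoxyphenoxy]benzene-1,3-dicarbaldehyde | O=Cc1cc(Br)cc(C=O)c1Oc2c(OCOC)cc(OC)c(OC)c2OC
F4 | step 16 | 5-bromo-2-[6-(methoxymethoxy)-2,3,4-trimethoxyphenoxy]benzene-1,3-diol | Oc1cc(Br)cc(O)c1Oc2c(OCOC)cc(OC)c(OC)c2OC
F5 | step 16 | 5-bromo-1,3-diethoxy-2-[6-(methoxymethoxy)-2,3,4-trimethoxyphenoxy]benzene | CCOc1cc(Br)cc(OCC)c1Oc2c(OCOC)cc(OC)c(OC)c2OC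
F6 | step 5 | ethyl (E)-3-ethoxy-4-[6-(methoxymethoxy)-2,3,4-trimethoxyphenoxy]but-2-enoate | CCOC(=O)/C=C(/OCC)COc1c(OCOC)cc(OC)c(OC)c1OC
F7 | step 5 | (E)-3-ethoxy-4-[6-(methoxymethoxy)-2,3,4-trimethoxyphenoxy]but-2-enoic acid | OC(=O)/C=C(/OCC)COc1c(OCOC)cc(OC)c(OC)c1OC
F8 | step 5 | (E)-3-ethoxy-4-[6-(methoxymethoxy)-2,3,4-trimethoxyphenoxy]but-2-enoyl chloride | ClC(=O)/C=C(/OCC)COc1c(OCOC)cc(OC)c(OC)c1OC
F9 | step 25 | henicosaacetate of 46 (all 21 hydroxyls acetylated) | CC(=O)Oc1cc(OC(C)=O)c(Oc2cc(OC(C)=O)c(Oc3cc(OC(C)=O)c(OC(C)=O)c(OC(C)=O)c3Oc3cc(OC(C)=O)c(Oc4c(Oc5cc(OC(C)=O)c(OC(C)=O)c(Oc6cc(OC(C)=O)c(OC(C)=O)c(OC(C)=O)c6Oc6cc(OC(C)=O)c(OC(C)=O)c(OC(C)=O)c6)c5)cc(OC(C)=O)c(OC(C)=O)c4OC(C)=O)c(OC(C)=O)c3)c(OC(C)=O)c2)c(OC(C)=O)c1
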